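**Retrosynthetic overview**
- The two ester C–O bonds are cut last: a double Mitsunobu esterification (inversion at C6) joins two molecules of 6-epi-incarvilline 15 to the unsymmetrical, benzyl-protected α-truxillic-type diacid 29, followed by O-debenzylation.
- The strategy rests on the cis-fused octahydrocyclopenta[c]pyridine of each amino alcohol: the piperidine C1–N2–C3–C4–C4a–C7a shares C4a–C7a with the cyclopentane C4a–C5–C6–C7–C7a. A 1,6-diyne tethered through C5–C6–C7 gives this skeleton when it takes up MeN=C=O, which supplies N2–CH3 and C3 as a carbonyl.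
- Ring order: the cyclopentene and the N-methyl-2-pyridone close together in the (2+2+2) step (C4a–C7a, N2–C1, C3–C4). One face-selective hydrogenation then sets C4, C4a and C7a; C7 and C6 are corrected through the C6 ketone; the lactam C=O is reduced away.
- The diyne comes from an anti-selective Pd/In propargylation of pent-3-ynal with (S)-but-3-yn-2-yl mesylate.
- The cyclobutane comes from methyl coumalate (4π photoclosure, hydrogenation), two amide-directed C–H arylations with different aryl iodides, and a resolution.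

Key step: step 5

Remark: diacid 29 carries two different aryl groups and is therefore chiral; its handedness is fixed by resolving 23, and the retained enantiomer 24 would be assigned by X-ray (anomalous scattering of S) before it is carried on.

**Route**

Step 1
Reactants: 1 (S)-but-3-yn-2-ol
Product: 2 (S)-but-3-yn-2-yl methanesulfonate
Conditions: MsCl, Et3N, CH2Cl2, −78 → 0 °C
Reagents that add atoms: methanesulfonyl chloride CS(=O)(=O)Cl
Why: O-sulfonylation of the secondary propargylic alcohol does not touch the C–O bond, so the (S) centre is retained.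

Step 2
Reactants: 3 pent-3-yn-1-ol
Product: 4 pent-3-ynal
Conditions: Dess–Martin periodinane, NaHCO3 (buffer), CH2Cl2, 0 °C; cold solution used at once
Reagents that add atoms: none
Why: Dess–Martin oxidation under buffered, non-basic conditions stops at the aldehyde, and immediate use limits isomerisation of the β,γ-alkynyl aldehyde to the allenal.

Step 3
Reactants: 2 (S)-but-3-yn-2-yl methanesulfonate; 4 pent-3-ynal
Product: 6 (3R,4S)-3-methylocta-1,6-diyn-4-ol, via allenylindium iodide mesylate 5 (not isolated)
Conditions: Pd(dppf)Cl2 (5 mol%), InI (1.4 equiv), THF–HMPA 3:1, 0 °C → rt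
Reagents that add atoms: none
Why: Marshall propargylation, in which Pd(0) displaces the mesylate anti (SN2′), transmetallation gives a configurationally stable allenylindium, and addition through a cyclic SE2′ transition state gives the anti adduct, so C3 (R) comes from net inversion of the mesylate centre and C4 (S) from the anti topology.

Step 4
Reactants: 6 (3R,4S)-3-methylocta-1,6-diyn-4-ol
Product: 7 tert-butyldimethyl{[(3R,4S)-3-methylocta-1,6-diyn-4-yl]oxy}silane
Conditions: TBSCl, imidazole, DMF, rt
Reagents that add atoms: tert-butyldimethylsilyl chloride CC(C)(C)[Si](C)(C)Cl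
Why: Standard silylation of a secondary alcohol; the bulky silyl ether later shields one face of the pyridone.

Step 5
Reactants: 7 tert-butyldimethyl{[(3R,4S)-3-methylocta-1,6-diyn-4-yl]oxy}silane; 8 methyl isocyanate
Product: 9 (6S,7R)-6-[(tert-butyldimethylsilyl)oxy]-2,4,7-trimethyl-2,5,6,7-tetrahydro-3H-cyclopenta[c]pyridin-3-one
Conditions: Ni(cod)2 (10 mol%), SIPr (10 mol%), MeNCO (3 equiv), toluene, rt; 7 added by syringe pump
Reagents that add atoms: none
Why: At Ni(0)–NHC the C=N bond of the isocyanate and the methyl-capped alkyne couple oxidatively to an azanickelacyclopentenone (C3–C4 formed), the tethered terminal alkyne inserts into the Ni–C bond (C4a–C7a formed), and C–N reductive elimination forms N2–C1. The closest known reaction is the Ni(0)/NHC-catalysed (2+2+2) cycloaddition of 1,6-diynes with isocyanates to fused 2-pyridones. The cyclopentene closes by 5-exo carbonickelation across the three-carbon tether, and the pyridone closes by C(sp2)–N reductive elimination from the seven-membered azanickelacycle. No stereocentre is formed, and C6 and C7 are untouched under these neutral conditions at room temperature. The step needs regioselectivity (carbonyl next to the methyl-bearing C4, nitrogen next to the unsubstituted C1); in this manifold the larger alkyne terminus ends up beside the carbonyl and the smaller one beside nitrogen, which here is secured by the size gap between C4–CH3 and C1–H and by the N-methyl group avoiding a peri substituent. Slow addition of 7 and excess isocyanate suppress oligomerisation of the terminal alkyne and isocyanurate formation.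

Step 6
Reactants: 9 (6S,7R)-6-[(tert-butyldimethylsilyl)oxy]-2,4,7-trimethyl-2,5,6,7-tetrahydro-3H-cyclopenta[c]pyridin-3-one
Product: 10 (4R,4aR,6S,7R,7aR)-6-[(tert-butyldimethylsilyl)oxy]-2,4,7-trimethyloctahydro-3H-cyclopenta[c]pyridin-3-one
Conditions: H2 (60 bar), 5% Rh/Al2O3, EtOH, 60 °C
Reagents that add atoms: none
Why: Heterogeneous hydrogenation of the 2-pyridone delivers hydrogen to C1/C7a and C4a/C4 from the face opposite both the C7 methyl and the C6 silyloxy group, so H-4, H-4a and H-7a end up mutually cis and the ring fusion is cis.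

Step 7
Reactants: 10 (4R,4aR,6S,7R,7aR)-6-[(tert-butyldimethylsilyl)oxy]-2,4,7-trimethyloctahydro-3H-cyclopenta[c]pyridin-3-one
Product: 11 (4R,4aR,6S,7R,7aR)-6-hydroxy-2,4,7-trimethyloctahydro-3H-cyclopenta[c]pyridin-3-one
Conditions: TBAF, THF, rt
Reagents that add atoms: none
Why: Fluoride-induced desilylation of a secondary TBS ether; the tertiary lactam is inert.

Step 8
Reactants: 11 (4R,4aR,6S,7R,7aR)-6-hydroxy-2,4,7-trimethyloctahydro-3H-cyclopenta[c]pyridin-3-one
Product: 12 (4R,4aR,7R,7aR)-2,4,7-trimethylhexahydro-1H-cyclopenta[c]pyridine-3,6(2H,4H)-dione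
Conditions: Dess–Martin periodinane, CH2Cl2, rt
Reagents that add atoms: none
Why: Dess–Martin oxidation of the secondary alcohol to the C6 ketone removes the C6 centre and makes C7 epimerisable.

Step 9
Reactants: 12 (4R,4aR,7R,7aR)-2,4,7-trimethylhexahydro-1H-cyclopenta[c]pyridine-3,6(2H,4H)-dione
Product: 13 (4R,4aR,7S,7aR)-2,4,7-trimethylhexahydro-1H-cyclopenta[c]pyridine-3,6(2H,4H)-dione
Conditions: DBU (0.3 equiv), CH2Cl2, rt
Reagents that add atoms: none
Why: Base-mediated equilibration through the ketone enolate moves the C7 methyl from the concave face (cis to C1) to the convex face (trans to C1), the more stable epimer, while the much less acidic lactam α-centre C4 is not touched.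

Step 10
Reactants: 13 (4R,4aR,7S,7aR)-2,4,7-trimethylhexahydro-1H-cyclopenta[c]pyridine-3,6(2H,4H)-dione
Product: 14 (4R,4aR,6S,7S,7aR)-6-hydroxy-2,4,7-trimethyloctahydro-3H-cyclopenta[c]pyridin-3-one
Conditions: NaBH4, MeOH, −20 °C
Reagents that add atoms: none
Why: Borohydride reduction of the ketone from the convex face of the cis-fused bicycle, as a small hydride does with 2-alkylcyclopentanones, gives the alcohol trans to the C7 methyl (6-epi series); the lactam is not reduced.

Step 11
Reactants: 14 (4R,4aR,6S,7S,7aR)-6-hydroxy-2,4,7-trimethyloctahydro-3H-cyclopenta[c]pyridin-3-one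
Product: 15 (4R,4aS,6S,7S,7aR)-2,4,7-trimethyloctahydro-1H-cyclopenta[c]pyridin-6-ol (6-epi-incarvilline)
Conditions: LiAlH4, THF, reflux; Fieser work-up
Reagents that add atoms: none
Why: Hydride reduction of the tertiary lactam to the N-methylpiperidine removes the C3 carbonyl without touching a stereocentre.

Step 12
Reactants: 16 methyl coumalate
Product: 18 cis-3-(methoxycarbonyl)cyclobutane-1-carboxylic acid, via photopyrone 17 (not isolated)
Conditions: hν (medium-pressure Hg lamp, Pyrex), CH2Cl2, 15 °C; then H2 (1 atm), Pt/C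
Reagents that add atoms: none
Why: Photochemical 4π-electrocyclisation of the 2-pyrone gives the bicyclic β-lactone; hydrogenolysis of its allylic C–O bond and syn hydrogenation of the cyclobutene from the face away from the carboxyl leave the two carbonyl groups cis on an achiral ring.

Step 13
Reactants: 18 cis-3-(methoxycarbonyl)cyclobutane-1-carboxylic acid; 19 2-(methylsulfanyl)aniline
Product: 20 methyl cis-3-{[2-(methylsulfanyl)phenyl]carbamoyl}cyclobutane-1-carboxylate
Conditions: EDC·HCl, DMAP (cat.), CH2Cl2, rt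
Reagents that add atoms: none
Why: Carbodiimide amide coupling installs the S,N-bidentate anilide that directs the two C–H arylations.

Step 14
Reactants: 21 4-iodo-2-methoxyphenol
Product: 22 1-(benzyloxy)-4-iodo-2-methoxybenzene
Conditions: BnBr, K2CO3, DMF, rt
Reagents that add atoms: benzyl bromide BrCc1ccccc1
Why: Williamson benzylation protects the phenol with a group that survives the Pd/Ag arylations and is removed by hydrogenolysis at the end.

Step 15
Reactants: 20 methyl cis-3-{[2-(methylsulfanyl)phenyl]carbamoyl}cyclobutane-1-carboxylate; 22 1-(benzyloxy)-4-iodo-2-methoxybenzene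
Product: 23 racemic all-cis methyl 2-[4-(benzyloxy)-3-methoxyphenyl]-3-{[2-(methylsulfanyl)phenyl]carbamoyl}cyclobutane-1-carboxylate
Conditions: Pd(OAc)2 (15 mol%), Ag2CO3 (1.5 equiv), PivOH (1 equiv), HFIP, 90 °C
Reagents that add atoms: none
Why: Amide-directed Pd(II)/Pd(IV) C(sp3)–H arylation; cyclopalladation occurs at a methylene C–H cis to the anilide, so the aryl group enters next to and cis to the amide (all-cis), either enantiotopic CH2 reacts (racemate), and HFIP/pivalic acid holds the reaction at mono-arylation.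

Step 16
Reactants: 23 racemic all-cis methyl 2-[4-(benzyloxy)-3-methoxyphenyl]-3-{[2-(methylsulfanyl)phenyl]carbamoyl}cyclobutane-1-carboxylate
Product: 24 the (1S,2S,3R) enantiomer of 23 (ring numbered C1 carbamoyl, C2 aryl, C3 CO2Me)
Conditions: preparative SFC, amylose tris(3,5-dimethylphenylcarbamate) phase, CO2/MeOH
Reagents that add atoms: none
Why: Resolution on a chiral stationary phase separates the two enantiomers of this UV-active amide ester, and later steps cannot racemise it because the aryl-bearing C2 is not epimerisable.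

Step 17
Reactants: 24 the (1S,2S,3R) enantiomer of 23
Product: 25 methyl (1R,2S,3R)-2-[4-(benzyloxy)-3-methoxyphenyl]-3-{[2-(methylsulfanyl)phenyl]carbamoyl}cyclobutane-1-carboxylate descriptors given for the ring numbered C1 carbamoyl, C2 aryl, C3 CO2Me (anilide now trans to aryl, ester still cis to aryl)
Conditions: LiOt-Bu (2 equiv), toluene, 50 °C
Reagents that add atoms: none
Why: Base-mediated epimerisation relieves the all-cis strain by inverting the carboxamide-bearing C1, which places the bulky anilide trans to the aryl group while the ester centre keeps its configuration.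

Step 18
Reactants: 25 the C1-epimerised amide ester; 26 1-(benzyloxy)-4-iodobenzene
Product: 27 methyl 2-[4-(benzyloxy)-3-methoxyphenyl]-4-[4-(benzyloxy)phenyl]-3-{[2-(methylsulfanyl)phenyl]carbamoyl}cyclobutane-1-carboxylate, (1R,2S,3R,4S) for the ring numbered C1 carbamoyl, C2 guaiacyl-type aryl, C3 CO2Me, C4 second aryl
Conditions: Pd(OAc)2 (15 mol%), Ag2CO3 (1.5 equiv), PivOH (1 equiv), t-BuOH, 75 °C
Reagents that add atoms: none
Why: A second amide-directed C–H arylation at the remaining methylene puts the new aryl cis to the anilide and trans to the ester and to the first aryl, which is the α-truxillate pattern (aryls trans, carbonyls trans, each aryl cis to one carbonyl).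

Step 19
Reactants: 27 the diaryl amide ester
Product: 28 N-Boc imide of 27 (tert-butyl N-acyl-N-[2-(methylsulfanyl)phenyl]carbamate)
Conditions: Boc2O, DMAP, MeCN, rt
Reagents that add atoms: di-tert-butyl dicarbonate CC(C)(C)OC(=O)OC(=O)OC(C)(C)C
Why: N-acylation of the secondary anilide with Boc2O twists and activates the amide for mild hydrolytic cleavage.

Step 20
Reactants: 28 N-Boc imide of 27
Product: 29 2-[4-(benzyloxy)-3-methoxyphenyl]-4-[4-(benzyloxy)phenyl]cyclobutane-1,3-dicarboxylic acid (α-truxillic configuration, enantiomer as in the SMILES)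
Conditions: LiOH·H2O, THF/MeOH/H2O, rt → 40 °C; then 1 M HCl
Reagents that add atoms: lithium hydroxide [Li+].[OH-]
Why: Hydroxide cleaves the activated N-Boc anilide at the acyl carbon and saponifies the methyl ester; the α-truxillate arrangement has no strain-driven reason to epimerise under these mild conditions.

Step 21
Reactants: 29 the protected diacid; 15 6-epi-incarvilline (2.4 equiv)
Product: 30 bis[(4R,4aS,6R,7S,7aR)-2,4,7-trimethyloctahydro-1H-cyclopenta[c]pyridin-6-yl] 2-[4-(benzyloxy)-3-methoxyphenyl]-4-[4-(benzyloxy)phenyl]cyclobutane-1,3-dicarboxylate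
Conditions: PPh3, DIAD, THF, 0 °C → rt
Reagents that add atoms: none
Why: Double Mitsunobu esterification, in which each carboxylate displaces the activated C6 oxygen by SN2 with inversion, turns (6S) into the required (6R) in both units; the tertiary amines are tolerated.

Step 22
Reactants: 30 the bis-benzyl ether diester
Product: 31 CNP0331906.2 (target)
Conditions: H2 (1 atm), 10% Pd/C, EtOAc–MeOH, rt
Reagents that add atoms: none
Why: Hydrogenolysis cleaves the two aryl benzyl ethers and leaves the alkyl esters, the N-methylpiperidines and the cyclobutane intact.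

**Compound list**
1 | (S)-but-3-yn-2-ol | C#C[C@H](C)O | starting material
2 | (S)-but-3-yn-2-yl methanesulfonate | C#C[C@H](C)OS(C)(=O)=O | intermediate
3 | pent-3-yn-1-ol | CC#CCCO | starting material
4 | pent-3-ynal | CC#CCC=O | intermediate
5 | (M)-buta-1,2-dien-1-ylindium(III) iodide methanesulfonate (not isolated) | C[CH]=[C@]=[CH][In](I)OS(C)(=O)=O | intermediate
6 | (3R,4S)-3-methylocta-1,6-diyn-4-ol | C#C[C@@H](C)[C@@H](O)CC#CC | intermediate
7 | tert-butyldimethyl{[(3R,4S)-3-methylocta-1,6-diyn-4-yl]oxy}silane | C#C[C@@H](C)[C@@H](O[Si](C)(C)C(C)(C)C)CC#CC | intermediate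
8 | methyl isocyanate | CN=C=O | starting material
9 | (6S,7R)-6-[(tert-butyldimethylsilyl)oxy]-2,4,7-trimethyl-2,5,6,7-tetrahydro-3H-cyclopenta[c]pyridin-3-one | CC(C)(C)[Si](C)(C)O[C@H]1Cc2c(cn(C)c(=O)c2C)[C@H]1C | intermediate
10 | (4R,4aR,6S,7R,7aR)-6-[(tert-butyldimethylsilyl)oxy]-2,4,7-trimethyloctahydro-3H-cyclopenta[c]pyridin-3-one | CC(C)(C)[Si](C)(C)O[C@H]1C[C@@H]2[C@@H](CN(C)C(=O)[C@@H]2C)[C@H]1C | intermediate
11 | (4R,4aR,6S,7R,7aR)-6-hydroxy-2,4,7-trimethyloctahydro-3H-cyclopenta[c]pyridin-3-one | O[C@H]1C[C@@H]2[C@@H](CN(C)C(=O)[C@@H]2C)[C@H]1C | intermediate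
12 | (4R,4aR,7R,7aR)-2,4,7-trimethylhexahydro-1H-cyclopenta[c]pyridine-3,6(2H,4H)-dione | O=C1C[C@@H]2[C@@H](CN(C)C(=O)[C@@H]2C)[C@H]1C | intermediate
13 | (4R,4aR,7S,7aR)-2,4,7-trimethylhexahydro-1H-cyclopenta[c]pyridine-3,6(2H,4H)-dione | O=C1C[C@@H]2[C@@H](CN(C)C(=O)[C@@H]2C)[C@@H]1C | intermediate
14 | (4R,4aR,6S,7S,7aR)-6-hydroxy-2,4,7-trimethyloctahydro-3H-cyclopenta[c]pyridin-3-one | O[C@H]1C[C@@H]2[C@@H](CN(C)C(=O)[C@@H]2C)[C@@H]1C | intermediate
15 | (4R,4aS,6S,7S,7aR)-2,4,7-trimethyloctahydro-1H-cyclopenta[c]pyridin-6-ol (6-epi-incarvilline) | O[C@H]1C[C@@H]2[C@@H](CN(C)C[C@@H]2C)[C@@H]1C | intermediate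
16 | methyl coumalate (methyl 2-oxo-2H-pyran-5-carboxylate) | COC(=O)C1=COC(=O)C=C1 | starting material
17 | methyl 3-oxo-2-oxabicyclo[2.2.0]hex-5-ene-6-carboxylate (racemic, cis-fused; not isolated) | COC(=O)C1=C[C@@H]2[C@H]1OC2=O | intermediate
18 | cis-3-(methoxycarbonyl)cyclobutane-1-carboxylic acid | OC(=O)[C@H]1C[C@@H](C(=O)OC)C1 | intermediate
19 | 2-(methylsulfanyl)aniline | CSc1ccccc1N | starting material
20 | methyl cis-3-{[2-(methylsulfanyl)phenyl]carbamoyl}cyclobutane-1-carboxylate | COC(=O)[C@H]1C[C@@H](C(=O)Nc2ccccc2SC)C1 | intermediate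
21 | 4-iodo-2-methoxyphenol | COc1cc(I)ccc1O | starting material
22 | 1-(benzyloxy)-4-iodo-2-methoxybenzene | COc1cc(I)ccc1OCc1ccccc1 | intermediate
23 | racemic all-cis methyl 2-[4-(benzyloxy)-3-methoxyphenyl]-3-{[2-(methylsulfanyl)phenyl]carbamoyl}cyclobutane-1-carboxylate (one enantiomer drawn) | COc1cc([C@H]2[C@@H](C(=O)Nc3ccccc3SC)C[C@H]2C(=O)OC)ccc1OCc1ccccc1 | intermediate
24 | (1S,2S,3R) enantiomer of 23, all-cis (C1 carbamoyl, C2 aryl, C3 CO2Me) | COc1cc([C@H]2[C@@H](C(=O)Nc3ccccc3SC)C[C@H]2C(=O)OC)ccc1OCc1ccccc1 | intermediate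
25 | (1R,2S,3R) C1-epimer of 24: anilide trans to aryl, ester cis to aryl | COc1cc([C@H]2[C@H](C(=O)Nc3ccccc3SC)C[C@H]2C(=O)OC)ccc1OCc1ccccc1 | intermediate
26 | 1-(benzyloxy)-4-iodobenzene | Ic1ccc(OCc2ccccc2)cc1 | starting material
27 | methyl (1R,2S,3R,4S)-2-[4-(benzyloxy)-3-methoxyphenyl]-4-[4-(benzyloxy)phenyl]-3-{[2-(methylsulfanyl)phenyl]carbamoyl}cyclobutane-1-carboxylate (descriptors for ring numbered C1 carbamoyl, C2 guaiacyl-type aryl, C3 CO2Me, C4 second aryl) | COc1cc([C@H]2[C@H](C(=O)Nc3ccccc3SC)[C@H](c3ccc(OCc4ccccc4)cc3)[C@H]2C(=O)OC)ccc1OCc1ccccc1 | intermediate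
28 | N-Boc imide of 27 | COc1cc([C@H]2[C@H](C(=O)N(C(=O)OC(C)(C)C)c3ccccc3SC)[C@H](c3ccc(OCc4ccccc4)cc3)[C@H]2C(=O)OC)ccc1OCc1ccccc1 | intermediate
29 | 2-[4-(benzyloxy)-3-methoxyphenyl]-4-[4-(benzyloxy)phenyl]cyclobutane-1,3-dicarboxylic acid, α-truxillic configuration, single enantiomer | COc1cc([C@H]2[C@H](C(=O)O)[C@H](c3ccc(OCc4ccccc4)cc3)[C@H]2C(=O)O)ccc1OCc1ccccc1 | intermediate
30 | bis[(4R,4aS,6R,7S,7aR)-2,4,7-trimethyloctahydro-1H-cyclopenta[c]pyridin-6-yl] diester of 29 | COc1cc([C@H]2[C@H](C(=O)O[C@@H]3C[C@@H]4[C@@H](CN(C)C[C@@H]4C)[C@@H]3C)[C@H](c3ccc(OCc4ccccc4)cc3)[C@H]2C(=O)O[C@@H]2C[C@@H]3[C@@H](CN(C)C[C@@H]3C)[C@@H]2C)ccc1OCc1ccccc1 | intermediate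
31 | CNP0331906.2 | COc1cc([C@H]2[C@H](C(=O)O[C@@H]3C[C@@H]4[C@@H](CN(C)C[C@@H]4C)[C@@H]3C)[C@H](c3ccc(O)cc3)[C@H]2C(=O)O[C@@H]2C[C@@H]3[C@@H](CN(C)C[C@@H]3C)[C@@H]2C)ccc1O | target

**Step count**
Total steps: 22. Longest linear sequence: 12 steps (steps 2, 3, 4–11, 21, 22 from pent-3-yn-1-ol; the same length from 1).

**Steps most likely to fail**

Step 5 (key cycloaddition). The isocyanate may be taken up the other way round (carbonyl bonded to the terminal alkyne carbon, nitrogen to the methyl-bearing one), because the steric difference between H and CH3 is small. The terminal alkyne may also oligomerise at nickel before the isocyanate is engaged. The fallback sets out from 7 and changes the control element to a removable blocking group in a metallacyclopentadiene manifold. Compound 7 would be C-silylated (n-BuLi, TMSCl, THF, −78 °C) to the trimethylsilyl-capped diyne F1. A cationic rhodium(I) catalyst ([Rh(cod)2]BF4, H8-BINAP, ClCH2CH2Cl, 60 °C, MeNCO) would then form a rhodacyclopentadiene. In it the isocyanate carbon should be delivered to the less hindered methyl-bearing α-carbon and the nitrogen to the silyl-bearing one, giving the 1-silyl pyridone F2. Fluoride protodesilylation at the carbon next to nitrogen (CsF, DMF–H2O, rt, conditions that spare the secondary TBS ether) would return the route at 9.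

Step 6 (pyridone hydrogenation). The tetrasubstituted C4=C4a bond may resist reduction, or double-bond migration on the metal surface may erode the all-cis delivery of hydrogen. The fallback sets out from 9 and splits the reduction in two. Mild hydrogenation (H2 1 atm, Pd/C, EtOH) should saturate only the C1=C7a enamide bond, anti to the C7 methyl, giving the α,β-unsaturated lactam (6S,7R,7aS)-6-[(tert-butyldimethylsilyl)oxy]-2,4,7-trimethyl-1,2,5,6,7,7a-hexahydro-3H-cyclopenta[c]pyridin-3-one F3. A homogeneous iridium catalyst for hindered olefins ([Ir(cod)(PCy3)(py)]BArF, H2 50 bar, CH2Cl2) would then add hydrogen to the tetrasubstituted C4=C4a bond from the convex face without isomerisation, returning the route at 10.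

Step 3 (propargylation). Pent-3-ynal may isomerise to the allenal or conjugated ynal before it is captured, which lowers conversion and gives adducts of the isomerised aldehyde. The fallback sets out from 2 and forms the C5–C6 bond by epoxide opening instead. The same Pd/InI propargylation with the stable (tert-butyldimethylsilyloxy)acetaldehyde would give the anti adduct (2R,3R)-1-[(tert-butyldimethylsilyl)oxy]-3-methylpent-4-yn-2-ol F4. TBAF would give (2R,3R)-3-methylpent-4-yne-1,2-diol F5. Selective primary tosylation (TsCl, pyridine, 0 °C) would give the monotosylate F6, and K2CO3 in MeOH would close (2R)-2-[(2R)-but-3-yn-2-yl]oxirane F7. Opening at the terminal carbon with excess 1-propynyllithium and BF3·OEt2 (THF, −78 °C) would return the route at 6 with the carbinol centre unchanged.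

**Further compounds**
F1 | step 5 | tert-butyldimethyl{[(3R,4S)-3-methyl-1-(trimethylsilyl)octa-1,6-diyn-4-yl]oxy}silane | C[Si](C)(C)C#C[C@@H](C)[C@@H](O[Si](C)(C)C(C)(C)C)CC#CC
F2 | step 5 | (6S,7R)-6-[(tert-butyldimethylsilyl)oxy]-2,4,7-trimethyl-1-(trimethylsilyl)-2,5,6,7-tetrahydro-3H-cyclopenta[c]pyridin-3-one | CC(C)(C)[Si](C)(C)O[C@H]1Cc2c(c([Si](C)(C)C)n(C)c(=O)c2C)[C@H]1C
F3 | step 6 | (6S,7R,7aS)-6-[(tert-butyldimethylsilyl)oxy]-2,4,7-trimethyl-1,2,5,6,7,7a-hexahydro-3H-cyclopenta[c]pyridin-3-one | CC(C)(C)[Si](C)(C)O[C@H]1CC2=C(C)C(=O)N(C)C[C@H]2[C@H]1C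
F4 | step 3 | (2R,3R)-1-[(tert-butyldimethylsilyl)oxy]-3-methylpent-4-yn-2-ol | C#C[C@@H](C)[C@@H](O)CO[Si](C)(C)C(C)(C)C
F5 | step 3 | (2R,3R)-3-methylpent-4-yne-1,2-diol | C#C[C@@H](C)[C@@H](O)CO
F6 | step 3 | (2R,3R)-2-hydroxy-3-methylpent-4-yn-1-yl 4-methylbenzenesulfonate | C#C[C@@H](C)[C@@H](O)COS(=O)(=O)c1ccc(C)cc1
F7 | step 3 | (2R)-2-[(2R)-but-3-yn-2-yl]oxirane | C#C[C@@H](C)[C@@H]1CO1
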